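**Retrosynthetic overview**

Locants: ring A = C1 (CO2Me), C2 (OMe), C3 (Me), C4 (O-acyl), C5 (Me), C6 (Me); ring B = C1′ (C=O), C2′ (OMe), C3′ (Me), C4′ (OH), C5′ (Cl), C6′ (Me). The depside bond O(C4)–C(=O) is cut first, giving a ring A phenol and a ring B aroyl chloride whose 4′-OH is masked as a MOM ether.
The plan rests on ring A. All six positions are substituted and the two meta oxygens (C2, C4) carry different partners, so the ring is built rather than substituted, by a photochemical diazo ketone/siloxyalkyne benzannulation that delivers O–C2 as a free phenol and O–C4 as a TIPS ether.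
C1, C6, C5 and C2 come from methyl (E)-5-diazo-3-methyl-4-oxohex-2-enoate, and C3 and C4 from 1-(triisopropylsiloxy)propyne. Bonds made: C5–C6 (Wolff shift), C2–C3 and C4–C5 ([2+2]), C1–C2 (6π ring closure).
The diazo ketone is used as the E isomer and is made by diazo transfer onto the ethyl ketone obtained from pentan-3-one and glyoxylic acid. The alkyne comes from ethyl acetate by ynolate homologation.
Ring order: ring B is bought as methyl atrarate and only decorated (Cl at C5′, MOM on O4′, Me on O2′, ester to acid chloride). Ring A is the only ring formed (step 5). The rings are joined in step 13 and unmasked in step 14.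

Key step: step 5

Remark: the target is achiral, so the only stereochemical element handled is the alkene geometry of the acyclic ring A precursors, which disappears on aromatisation; glyoxylic acid is taken as its commercial monohydrate.

**Route**

Step 1
Reactants: 1 pentan-3-one; 2 glyoxylic acid
Product: 3 (E)-3-methyl-4-oxohex-2-enoic acid
Conditions: 85% H3PO4, 80 °C (1 in excess)
Reagents that add atoms: none
Why: Acid-catalysed crossed aldol condensation: glyoxylic acid cannot enolise and is the better electrophile, the symmetrical ketone offers only one kind of α-carbon so no regiochemical question arises, and dehydration under equilibrating conditions should favour the open-chain E acid (CO2H trans to the propanoyl group), which is purified by crystallisation.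

Step 2
Reactants: 3 (E)-3-methyl-4-oxohex-2-enoic acid
Product: 4 methyl (E)-3-methyl-4-oxohex-2-enoate
Conditions: MeI, KHCO3, DMF, rt
Reagents that add atoms: iodomethane, CI
Why: SN2 O-alkylation of the carboxylate under nearly neutral conditions esterifies without acid or free methanol, so neither conjugate addition to the 4-oxoenoate nor loss of the E geometry is expected.

Step 3
Reactants: 4 methyl (E)-3-methyl-4-oxohex-2-enoate
Product: 6 methyl (E)-5-diazo-3-methyl-4-oxohex-2-enoate, via trifluoroacetyl ketone 5 (not isolated)
Conditions: LiN(SiMe3)2, THF, −78 °C; CF3CO2CH2CF3, −78 °C; aq. HCl work-up; crude 5, MsN3, Et3N, H2O, MeCN, rt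
Reagents that add atoms: methanesulfonyl azide, CS(=O)(=O)N=[N+]=[N-] (N2 of 6); 2,2,2-trifluoroethyl trifluoroacetate, O=C(OCC(F)(F)F)C(F)(F)F (CF3CO of 5 only)
Why: Detrifluoroacetylative diazo transfer: kinetic deprotonation at the ethyl CH2 (α′ to the enone) and Claisen-type C-trifluoroacetylation activate that carbon, the sulfonyl azide then delivers N2 while CF3CO leaves as the N-acylsulfonamide, and this way is chosen over acylation of diazoethane by an acid chloride because a diazoalkane would add as a 1,3-dipole across the doubly activated C=C.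

Step 4
Reactants: 7 ethyl acetate
Product: 10 1-(triisopropylsiloxy)prop-1-yne, via lithium dibromoenolate 8 (not isolated), via lithium propynolate 9 (not isolated)
Conditions: CH2Br2, lithium 2,2,6,6-tetramethylpiperidide, THF, −78 °C; 7; LiN(SiMe3)2; n-BuLi, −78 °C → rt; TIPSCl, 0 °C → rt
Reagents that add atoms: dibromomethane, BrCBr; triisopropylsilyl chloride, CC(C)[Si](Cl)(C(C)C)C(C)C; lithium 2,2,6,6-tetramethylpiperidide, [Li+].CC1(C)CCCC(C)(C)[N-]1 (Li of 8 and 9 only)
Why: Kowalski ester homologation: LiCHBr2 adds to the ester, the amide base turns the adduct into dibromoenolate 8, Br/Li exchange triggers the 1,2-shift to ynolate 9, and the bulky silyl chloride traps it on oxygen rather than on carbon.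

Step 5
Reactants: 6 methyl (E)-5-diazo-3-methyl-4-oxohex-2-enoate; 10 1-(triisopropylsiloxy)prop-1-yne
Product: 15 methyl 2-hydroxy-3,5,6-trimethyl-4-(triisopropylsiloxy)benzoate, via vinylketene 11 (not isolated), via alkenylcyclobutenone 12 (not isolated), via dienylketene 13 (not isolated), via cyclohexadienone 14 (not isolated)
Conditions: hν (254 nm, Vycor), 10 (1.5 equiv), degassed ClCH2CH2Cl, rt; then 80 °C
Reagents that add atoms: none
Why: Light expels N2 from 6 and the alkenyl group shifts from the carbonyl carbon to the diazo carbon (photochemical Wolff rearrangement, new bond C5–C6), giving vinylketene 11. The nucleophilic methyl-bearing carbon of ynol ether 10 attacks the ketene carbonyl carbon, and the [2+2] cycloaddition (C2–C3 and C4–C5) gives alkenylcyclobutenone 12, whose former ketene bond C2–C5 then breaks in a reversible 4π electrocyclic opening (light or 80 °C) to dienylketene 13. Ring A closes by a thermal disrotatory 6π electrocyclisation of 13 (C1–C2) and the β-keto ester 14 so formed enolises at once to phenol 15; the closest known reaction type is the Danheiser benzannulation in its photochemical diazo ketone version with siloxyalkynes, which gives resorcinol monosilyl ethers. No stereocentre survives, since the quaternary carbon of 12 and the C1–H carbon of 14 are both flattened on the way to the arene. The selectivity needed is the orientation of the [2+2] step, and the oxygen-induced polarisation of 10 secures it, so that the alkyne methyl ends at C3 between the two oxygens, the ketene oxygen becomes the free C2–OH next to the ester, and the ynol oxygen stays silylated at C4. The E geometry of 6 keeps the ester carbonyl away from the ketene carbon (no 6π oxa-closure to a 2-pyranone) and turns H rather than CO2Me towards the inside of the closing triene.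

Step 6
Reactants: 15 methyl 2-hydroxy-3,5,6-trimethyl-4-(triisopropylsiloxy)benzoate
Product: 16 methyl 2-methoxy-3,5,6-trimethyl-4-(triisopropylsiloxy)benzoate
Conditions: MeI, K2CO3, acetone, reflux
Reagents that add atoms: iodomethane, CI
Why: Williamson ether synthesis: the only free OH is the C2 phenol, whose hydrogen bond to the ester is weakened because the C6 methyl twists the ester out of plane, while the TIPS ether, shielded by the C3 and C5 methyl groups, should withstand anhydrous carbonate.

Step 7
Reactants: 16 methyl 2-methoxy-3,5,6-trimethyl-4-(triisopropylsiloxy)benzoate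
Product: 17 methyl 4-hydroxy-2-methoxy-3,5,6-trimethylbenzoate
Conditions: Bu4NF, AcOH, THF, 0 °C → rt
Reagents that add atoms: none
Why: Fluoride-induced cleavage of the aryl silyl ether is driven by the Si–F bond and the good phenoxide leaving group, and the acetic acid buffer protonates the phenoxide and spares the methyl ester.

Step 8
Reactants: 18 methyl 2,4-dihydroxy-3,6-dimethylbenzoate (methyl atrarate)
Product: 19 methyl 5-chloro-2,4-dihydroxy-3,6-dimethylbenzoate
Conditions: SO2Cl2 (1 equiv), CH2Cl2–Et2O, 0 °C
Reagents that add atoms: sulfuryl chloride, O=S(=O)(Cl)Cl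
Why: Electrophilic aromatic chlorination goes to C5′, the only unsubstituted ring position, which is ortho to the 4′-OH and para to the 2′-OH.

Step 9
Reactants: 19 methyl 5-chloro-2,4-dihydroxy-3,6-dimethylbenzoate
Product: 20 methyl 5-chloro-2-hydroxy-4-(methoxymethoxy)-3,6-dimethylbenzoate
Conditions: MOMCl (1.1 equiv), K2CO3, acetone, 0 °C → rt
Reagents that add atoms: chloromethyl methyl ether, COCCl
Why: Selective O-alkylation: the 4′-OH, acidified by the ortho chlorine and not hydrogen-bonded, is deprotonated and alkylated first, whereas the 2′-OH is held in a chelate with the ester carbonyl.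

Step 10
Reactants: 20 methyl 5-chloro-2-hydroxy-4-(methoxymethoxy)-3,6-dimethylbenzoate
Product: 21 methyl 5-chloro-2-methoxy-4-(methoxymethoxy)-3,6-dimethylbenzoate
Conditions: MeI, K2CO3, DMF, 50 °C
Reagents that add atoms: iodomethane, CI
Why: Williamson methylation of the remaining chelated 2′-OH under more forcing conditions (polar aprotic solvent, warming), to which the MOM acetal, the aryl chloride and the hindered ester are inert.

Step 11
Reactants: 21 methyl 5-chloro-2-methoxy-4-(methoxymethoxy)-3,6-dimethylbenzoate
Product: 22 5-chloro-2-methoxy-4-(methoxymethoxy)-3,6-dimethylbenzoic acid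
Conditions: KOH, DMSO–H2O, 90 °C; then cold 1 M HCl to pH 3
Reagents that add atoms: potassium hydroxide, [K+].[OH-] (O of the new carboxyl OH)
Why: Saponification of a di-ortho-substituted benzoate needs poorly solvated hydroxide in hot aqueous DMSO, and the MOM ether is base-stable and survives the brief cold acidification.

Step 12
Reactants: 22 5-chloro-2-methoxy-4-(methoxymethoxy)-3,6-dimethylbenzoic acid
Product: 23 5-chloro-2-methoxy-4-(methoxymethoxy)-3,6-dimethylbenzoyl chloride (used crude)
Conditions: Me2C=C(Cl)NMe2, CH2Cl2, 0 °C → rt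
Reagents that add atoms: 1-chloro-N,N,2-trimethylprop-1-en-1-amine, CC(C)=C(Cl)N(C)C
Why: The α-chloroenamine converts the acid into the acid chloride under neutral conditions, giving an amide instead of HCl, so the acid-labile MOM ether is kept.

Step 13
Reactants: 17 methyl 4-hydroxy-2-methoxy-3,5,6-trimethylbenzoate; 23 5-chloro-2-methoxy-4-(methoxymethoxy)-3,6-dimethylbenzoyl chloride
Product: 25 methyl 4-{[5-chloro-2-methoxy-4-(methoxymethoxy)-3,6-dimethylbenzoyl]oxy}-2-methoxy-3,5,6-trimethylbenzoate, via sodium phenoxide 24 (not isolated)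
Conditions: 17, NaH, THF, 0 °C; then 23, rt → 50 °C
Reagents that add atoms: sodium hydride, [Na+].[H-] (Na of 24 only)
Why: Anhydrous acylation of a preformed phenoxide by an aroyl chloride (nucleophilic acyl substitution): the fully ionised nucleophile and the most reactive acyl donor are used because both partners are di-ortho-substituted, and ring A offers no other nucleophilic site.

Step 14
Reactants: 25 MOM-protected depside
Product: 26 methyl 4-[(5-chloro-4-hydroxy-2-methoxy-3,6-dimethylbenzoyl)oxy]-2-methoxy-3,5,6-trimethylbenzoate (target CNP0192286.0)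
Conditions: 3 M aq. HCl, THF, 45 °C
Reagents that add atoms: none
Why: Acid hydrolysis of the MOM acetal runs through its oxocarbenium ion, while both esters are flanked by two ortho substituents and resist addition–elimination hydrolysis under these mild conditions.

**Compound list**

1 | pentan-3-one | CCC(=O)CC | starting material
2 | glyoxylic acid (used as monohydrate) | O=CC(=O)O | starting material
3 | (E)-3-methyl-4-oxohex-2-enoic acid | CCC(=O)/C(C)=C/C(=O)O | intermediate
4 | methyl (E)-3-methyl-4-oxohex-2-enoate | CCC(=O)/C(C)=C/C(=O)OC | intermediate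
5 | methyl (E)-7,7,7-trifluoro-3,5-dimethyl-4,6-dioxohept-2-enoate (racemic, enolisable) | COC(=O)/C=C(\C)C(=O)C(C)C(=O)C(F)(F)F | intermediate
6 | methyl (E)-5-diazo-3-methyl-4-oxohex-2-enoate | COC(=O)/C=C(\C)C(=O)C(C)=[N+]=[N-] | intermediate
7 | ethyl acetate | CCOC(C)=O | starting material
8 | lithium 1,1-dibromoprop-1-en-2-olate | CC([O-])=C(Br)Br.[Li+] | intermediate
9 | lithium prop-1-yn-1-olate | CC#C[O-].[Li+] | intermediate
10 | 1-(triisopropylsiloxy)prop-1-yne | CC#CO[Si](C(C)C)(C(C)C)C(C)C | intermediate
11 | methyl (E)-3,4-dimethyl-5-oxopenta-2,4-dienoate (vinylketene) | COC(=O)/C=C(\C)C(C)=C=O | intermediate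
12 | methyl (E)-3-[1,3-dimethyl-4-oxo-2-(triisopropylsiloxy)cyclobut-2-en-1-yl]but-2-enoate (racemic) | COC(=O)/C=C(\C)C1(C)C(=O)C(C)=C1O[Si](C(C)C)(C(C)C)C(C)C | intermediate
13 | methyl (2E,4E)-3,4,6-trimethyl-7-oxo-5-(triisopropylsiloxy)hepta-2,4,6-trienoate (dienylketene) | O=C=C(C)/C(O[Si](C(C)C)(C(C)C)C(C)C)=C(C)\C(C)=C\C(=O)OC | intermediate
14 | methyl 2,3,5-trimethyl-6-oxo-4-(triisopropylsiloxy)cyclohexa-2,4-diene-1-carboxylate (racemic) | COC(=O)C1C(C)=C(C)C(O[Si](C(C)C)(C(C)C)C(C)C)=C(C)C1=O | intermediate
15 | methyl 2-hydroxy-3,5,6-trimethyl-4-(triisopropylsiloxy)benzoate | COC(=O)c1c(C)c(C)c(O[Si](C(C)C)(C(C)C)C(C)C)c(C)c1O | intermediate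
16 | methyl 2-methoxy-3,5,6-trimethyl-4-(triisopropylsiloxy)benzoate | COC(=O)c1c(C)c(C)c(O[Si](C(C)C)(C(C)C)C(C)C)c(C)c1OC | intermediate
17 | methyl 4-hydroxy-2-methoxy-3,5,6-trimethylbenzoate | COC(=O)c1c(C)c(C)c(O)c(C)c1OC | intermediate
18 | methyl 2,4-dihydroxy-3,6-dimethylbenzoate (methyl atrarate) | COC(=O)c1c(C)cc(O)c(C)c1O | starting material
19 | methyl 5-chloro-2,4-dihydroxy-3,6-dimethylbenzoate | COC(=O)c1c(C)c(Cl)c(O)c(C)c1O | intermediate
20 | methyl 5-chloro-2-hydroxy-4-(methoxymethoxy)-3,6-dimethylbenzoate | COC(=O)c1c(C)c(Cl)c(OCOC)c(C)c1O | intermediate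
21 | methyl 5-chloro-2-methoxy-4-(methoxymethoxy)-3,6-dimethylbenzoate | COC(=O)c1c(C)c(Cl)c(OCOC)c(C)c1OC | intermediate
22 | 5-chloro-2-methoxy-4-(methoxymethoxy)-3,6-dimethylbenzoic acid | OC(=O)c1c(C)c(Cl)c(OCOC)c(C)c1OC | intermediate
23 | 5-chloro-2-methoxy-4-(methoxymethoxy)-3,6-dimethylbenzoyl chloride | ClC(=O)c1c(C)c(Cl)c(OCOC)c(C)c1OC | intermediate
24 | sodium 3-methoxy-4-(methoxycarbonyl)-2,5,6-trimethylphenoxide | COC(=O)c1c(C)c(C)c([O-])c(C)c1OC.[Na+] | intermediate
25 | methyl 4-{[5-chloro-2-methoxy-4-(methoxymethoxy)-3,6-dimethylbenzoyl]oxy}-2-methoxy-3,5,6-trimethylbenzoate | COC(=O)c1c(C)c(C)c(OC(=O)c2c(C)c(Cl)c(OCOC)c(C)c2OC)c(C)c1OC | intermediate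
26 | methyl 4-[(5-chloro-4-hydroxy-2-methoxy-3,6-dimethylbenzoyl)oxy]-2-methoxy-3,5,6-trimethylbenzoate | COC(=O)c1c(C)c(C)c(OC(=O)c2c(C)c(Cl)c(O)c(C)c2OC)c(C)c1OC | target

**Step count and risks**

Total step count: 14.
Longest linear sequence: 8 steps (1, 2, 3, 5, 6, 7, 13, 14). The ring B branch has 7 steps (8 to 14) and the alkyne branch joins after 1 step.

Steps most likely to fail:

Step 5 (key step).
- A 1,2-hydrogen shift from the α-methyl group may compete with the Wolff shift.
- Light may isomerise the enoate from E to Z, after which the ester carbonyl can capture the ketene.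
- The cycloaddition of a disubstituted ketene may be sluggish, and the 6π closure to a fully substituted ring may be slow.

Fallback: ring A by substitution on a preformed arene, setting out from methyl atrarate 18 and returning at 15. The only free position, C5, is formylated (Cl2CHOMe, TiCl4, CH2Cl2, Rieche formylation) to methyl 5-formyl-2,4-dihydroxy-3,6-dimethylbenzoate F1. Ionic hydrogenation of the ortho-hydroxy aldehyde (Et3SiH, CF3CO2H) gives methyl 2,4-dihydroxy-3,5,6-trimethylbenzoate F2. Silylation of the non-chelated C4 hydroxyl (TIPSOTf, 2,6-lutidine, CH2Cl2) then gives 15.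

Step 3.
- The enolate may undergo Michael-type self-condensation with the strongly electrophilic oxoenoate.
- Deprotonation may occur at the C3 methyl group instead of the ethyl CH2.
- Acylation may take place on oxygen instead of carbon.

Fallback: the diazo group is installed before the double bond, setting out from pentan-3-one 1 and returning at 6. The same two-stage diazo transfer on this simple ketone, which holds no Michael acceptor, passes through 1,1,1-trifluoro-3-methylhexane-2,4-dione F3 and gives 2-diazopentan-3-one F4. Deprotonation at the α′ CH2 (LiN(iPr)2, THF, −78 °C) and aldol addition to methyl glyoxylate give methyl 5-diazo-2-hydroxy-3-methyl-4-oxohexanoate F5, a diastereomer mixture of no consequence. Mesylation (MsCl, Et3N, CH2Cl2) gives methyl 5-diazo-3-methyl-2-(methylsulfonyloxy)-4-oxohexanoate F6. E1cB elimination (DBU) installs the E double bond last and gives 6.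

Step 13.
- Acylation between two di-ortho-substituted partners may be too slow.
- Hydrolysis of the acyl donor or loss of the MOM group during activation could then take over.

Fallback: acylium-type activation under acidic conditions with a benzyl ether in place of the MOM ether, setting out from 19 (with phenol 17 as partner) and returning at 26. Benzylation of the 4′-OH (BnBr, K2CO3, acetone) gives methyl 4-benzyloxy-5-chloro-2-hydroxy-3,6-dimethylbenzoate F7. Methylation (MeI, K2CO3, DMF) gives methyl 4-benzyloxy-5-chloro-2-methoxy-3,6-dimethylbenzoate F8, and saponification (KOH, DMSO–H2O) gives 4-benzyloxy-5-chloro-2-methoxy-3,6-dimethylbenzoic acid F9. (CF3CO)2O in toluene converts F9 into 4-benzyloxy-5-chloro-2-methoxy-3,6-dimethylbenzoic trifluoroacetic anhydride F10. This donor is little affected by ortho substituents and acylates 17 to methyl 4-[(4-benzyloxy-5-chloro-2-methoxy-3,6-dimethylbenzoyl)oxy]-2-methoxy-3,5,6-trimethylbenzoate F11. Hydrogenolysis (H2, Pd/C, EtOAc, stopped after one equivalent so that the aryl chloride is kept) gives 26.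

**Further compounds**

F1 | step 5 | methyl 5-formyl-2,4-dihydroxy-3,6-dimethylbenzoate | COC(=O)c1c(C)c(C=O)c(O)c(C)c1O
F2 | step 5 | methyl 2,4-dihydroxy-3,5,6-trimethylbenzoate | COC(=O)c1c(C)c(C)c(O)c(C)c1O
F3 | step 3 | 1,1,1-trifluoro-3-methylhexane-2,4-dione (racemic) | CCC(=O)C(C)C(=O)C(F)(F)F
F4 | step 3 | 2-diazopentan-3-one | CCC(=O)C(C)=[N+]=[N-]
F5 | step 3 | methyl 5-diazo-2-hydroxy-3-methyl-4-oxohexanoate (diastereomer mixture) | COC(=O)C(O)C(C)C(=O)C(C)=[N+]=[N-]
F6 | step 3 | methyl 5-diazo-3-methyl-2-(methylsulfonyloxy)-4-oxohexanoate (diastereomer mixture) | COC(=O)C(OS(C)(=O)=O)C(C)C(=O)C(C)=[N+]=[N-]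
F7 | step 13 | methyl 4-benzyloxy-5-chloro-2-hydroxy-3,6-dimethylbenzoate | COC(=O)c1c(C)c(Cl)c(OCc2ccccc2)c(C)c1O
F8 | step 13 | methyl 4-benzyloxy-5-chloro-2-methoxy-3,6-dimethylbenzoate | COC(=O)c1c(C)c(Cl)c(OCc2ccccc2)c(C)c1OC
F9 | step 13 | 4-benzyloxy-5-chloro-2-methoxy-3,6-dimethylbenzoic acid | OC(=O)c1c(C)c(Cl)c(OCc2ccccc2)c(C)c1OC
F10 | step 13 | 4-benzyloxy-5-chloro-2-methoxy-3,6-dimethylbenzoic trifluoroacetic anhydride | O=C(OC(=O)C(F)(F)F)c1c(C)c(Cl)c(OCc2ccccc2)c(C)c1OC
F11 | step 13 | methyl 4-[(4-benzyloxy-5-chloro-2-methoxy-3,6-dimethylbenzoyl)oxy]-2-methoxy-3,5,6-trimethylbenzoate | COC(=O)c1c(C)c(C)c(OC(=O)c2c(C)c(Cl)c(OCc3ccccc3)c(C)c2OC)c(C)c1OC
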